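**Plan**

- Retrosynthesis: the C1–acyl bond of ring A is cut first (Friedel–Crafts, the last forward step). Ring A is then cut at C1–C2, C2–C3 and C5–C6 into (triisopropylsiloxy)ethyne and a 3-siloxycyclobutenone that already carries both arylmethyl arms.
- Enabling feature: ring A is a hexasubstituted benzene with oxygen on C2, C4 and C6, the arylmethyl arms on C3 and C5 and the acyl group on C1. With C1 left as CH this is the 1,3,5-trioxygenated pattern that a cyclobutenone/oxyalkyne benzannulation assembles.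
- The cyclobutenone is cut across its ring into an arm B ketene (from a 3-arylpropanoyl chloride) and an arm C siloxyalkyne (from an arylacetate). Both aryl units come from 2-methylphloroglucinol by acylation, etherification, bromination and organozinc coupling.
- Forward order: rings B and C are bought and dressed, the four-membered ring is made by ketene–alkyne [2+2] addition, ring A arises in the benzannulation, and desilylation, hydrogenolysis and C1 acylation finish the target.
- Stereochemistry: the only stereocentre comes from (R)-2-methylbutanoic acid, introduced as its acid chloride in the last step.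

Key step: step 16

Remark: ring A is numbered with the 2-methylbutanoyl carbon as C1, the arm to the acetyl ring (ring B) on C3 and the arm to the isobutyryl ring (ring C) on C5; the two organozinc bromide solutions and 3-phenylisoxazole are taken as purchased.

Abbreviations: ArB = 3-acetyl-2,6-bis(benzyloxy)-4-methoxy-5-methylphenyl; ArC = 2,6-bis(benzyloxy)-4-methoxy-3-methyl-5-[2-methyl-1-(triisopropylsiloxy)prop-1-enyl]phenyl. The ring C ketone is carried as this silyl enol ether from step 11 to step 17 because it would not survive the organolithium reagents of step 13.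

**Route**

Step 1
Reactants: 1 2-methylbenzene-1,3,5-triol
Product: 2 1-(2,4,6-trihydroxy-3-methylphenyl)ethanone
Conditions: AcCl (1.1 equiv), AlCl3 (3.5 equiv), PhNO2–CH2Cl2, 0 °C to rt
Reagents that add atoms: acetyl chloride CC(=O)Cl
Why: Friedel–Crafts acylation of the phloroglucinol nucleus; the two free ring carbons of 1 are equivalent and the acyl group deactivates the ring against a second acylation.

Step 2
Reactants: 2 1-(2,4,6-trihydroxy-3-methylphenyl)ethanone
Product: 3 1-[4,6-bis(benzyloxy)-2-hydroxy-3-methylphenyl]ethanone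
Conditions: BnBr (2.1 equiv), K2CO3, DMF, rt
Reagents that add atoms: benzyl bromide BrCc1ccccc1
Why: Williamson etherification in which the hydroxyl between the acetyl group and the ring methyl group, the most hindered one and the one held in the stronger hydrogen bond to the carbonyl oxygen, should react last, so two equivalents of benzyl bromide should cap the other two.

Step 3
Reactants: 3 1-[4,6-bis(benzyloxy)-2-hydroxy-3-methylphenyl]ethanone
Product: 4 1-[4,6-bis(benzyloxy)-2-methoxy-3-methylphenyl]ethanone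
Conditions: MeI (excess), K2CO3, DMF, 50 °C
Reagents that add atoms: iodomethane CI
Why: Williamson etherification under more forcing conditions methylates the remaining chelated hydroxyl and fixes the methoxy group between the acyl and methyl substituents, as in rings B and C of the target.

Step 4
Reactants: 4 1-[4,6-bis(benzyloxy)-2-methoxy-3-methylphenyl]ethanone
Product: 5 1-[2,4-bis(benzyloxy)-3-bromo-6-methoxy-5-methylphenyl]ethanone
Conditions: NBS, MeCN, 0 °C to rt, dark
Reagents that add atoms: N-bromosuccinimide O=C1CCC(=O)N1Br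
Why: Electrophilic aromatic bromination at the only unsubstituted ring carbon, which is ortho to two benzyloxy groups and para to the methoxy group, under neutral conditions that do not enolise the twisted ketone.

Step 5
Reactants: 5 1-[2,4-bis(benzyloxy)-3-bromo-6-methoxy-5-methylphenyl]ethanone
Product: 6 ethyl 3-[3-acetyl-2,6-bis(benzyloxy)-4-methoxy-5-methylphenyl]propanoate
Conditions: BrZnCH2CH2CO2Et (0.5 M in THF), Pd(OAc)2 (cat.), SPhos, THF, 60 °C
Reagents that add atoms: (3-ethoxy-3-oxopropyl)zinc bromide CCOC(=O)CC[Zn]Br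
Why: Negishi coupling of a primary alkylzinc halide with a di-ortho-alkoxy aryl bromide, for which the bulky biarylphosphine eases oxidative addition and reductive elimination, while the organozinc reagent leaves ketone and ester untouched.

Step 6
Reactants: 6 ethyl 3-[3-acetyl-2,6-bis(benzyloxy)-4-methoxy-5-methylphenyl]propanoate
Product: 7 3-[3-acetyl-2,6-bis(benzyloxy)-4-methoxy-5-methylphenyl]propanoic acid
Conditions: LiOH, THF–MeOH–H2O, rt; then 1 M HCl
Reagents that add atoms: lithium hydroxide [Li+].[OH-]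
Why: Saponification of the unhindered ethyl ester, to which the di-ortho-substituted aryl ketone and the benzyl ethers are inert at room temperature.

Step 7
Reactants: 1 2-methylbenzene-1,3,5-triol
Product: 8 2-methyl-1-(2,4,6-trihydroxy-3-methylphenyl)propan-1-one
Conditions: i-PrCOCl (1.1 equiv), AlCl3 (3.5 equiv), PhNO2–CH2Cl2, 0 °C to rt
Reagents that add atoms: isobutyryl chloride CC(C)C(=O)Cl
Why: Friedel–Crafts acylation as in step 1, again at one of two equivalent ring carbons.

Step 8
Reactants: 8 2-methyl-1-(2,4,6-trihydroxy-3-methylphenyl)propan-1-one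
Product: 9 1-[4,6-bis(benzyloxy)-2-hydroxy-3-methylphenyl]-2-methylpropan-1-one
Conditions: BnBr (2.1 equiv), K2CO3, DMF, rt
Reagents that add atoms: benzyl bromide BrCc1ccccc1
Why: Williamson etherification with the same site selectivity as in step 2, the chelated hydroxyl next to the ring methyl group being left free.

Step 9
Reactants: 9 1-[4,6-bis(benzyloxy)-2-hydroxy-3-methylphenyl]-2-methylpropan-1-one
Product: 10 1-[4,6-bis(benzyloxy)-2-methoxy-3-methylphenyl]-2-methylpropan-1-one
Conditions: MeI (excess), K2CO3, DMF, 50 °C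
Reagents that add atoms: iodomethane CI
Why: Williamson etherification of the last, chelated hydroxyl as in step 3.

Step 10
Reactants: 10 1-[4,6-bis(benzyloxy)-2-methoxy-3-methylphenyl]-2-methylpropan-1-one
Product: 11 1-[2,4-bis(benzyloxy)-3-bromo-6-methoxy-5-methylphenyl]-2-methylpropan-1-one
Conditions: NBS, MeCN, 0 °C to rt, dark
Reagents that add atoms: N-bromosuccinimide O=C1CCC(=O)N1Br
Why: Electrophilic aromatic bromination at the single free ring carbon as in step 4.

Step 11
Reactants: 11 1-[2,4-bis(benzyloxy)-3-bromo-6-methoxy-5-methylphenyl]-2-methylpropan-1-one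
Product: 12 [1-(2,4-bis(benzyloxy)-3-bromo-6-methoxy-5-methylphenyl)-2-methylprop-1-enyl]oxy-triisopropylsilane
Conditions: i-Pr3SiOTf, Et3N, CH2Cl2, 0 °C to rt
Reagents that add atoms: triisopropylsilyl trifluoromethanesulfonate CC(C)[Si](OS(=O)(=O)C(F)(F)F)(C(C)C)C(C)C
Why: Soft enolisation with a silyl triflate and a tertiary amine turns the isobutyryl ketone into its silyl enol ether, which has no E/Z isomers because the alkene carbon bears two methyl groups and which masks the carbonyl group until fluoride releases it in step 17.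

Step 12
Reactants: 12 [1-(2,4-bis(benzyloxy)-3-bromo-6-methoxy-5-methylphenyl)-2-methylprop-1-enyl]oxy-triisopropylsilane
Product: 13 ethyl 2-ArC-acetate
Conditions: BrZnCH2CO2Et (0.5 M in Et2O), Pd2(dba)3 (cat.), SPhos, THF, 65 °C
Reagents that add atoms: (2-ethoxy-2-oxoethyl)zinc bromide CCOC(=O)C[Zn]Br
Why: Palladium-catalysed coupling of a Reformatsky reagent with the aryl bromide (Negishi-type arylation of a zinc ester enolate) should give the arylacetate under nearly neutral conditions that the silyl enol ether and the benzyl ethers tolerate.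

Step 13
Reactants: 13 ethyl 2-ArC-acetate
Product: 16 triisopropyl[(3-ArC-prop-1-yn-1-yl)oxy]silane, via lithium dibromoenolate 14 (not isolated), via lithium ynolate 15 (not isolated)
Conditions: CH2Br2, lithium 2,2,6,6-tetramethylpiperidide, THF, −78 °C; LiN(SiMe3)2, −78 °C; n-BuLi, −78 to 0 °C; i-Pr3SiOTf, −78 °C to rt
Reagents that add atoms: dibromomethane BrCBr; triisopropylsilyl trifluoromethanesulfonate CC(C)[Si](OS(=O)(=O)C(F)(F)F)(C(C)C)C(C)C
Why: Kowalski ynolate synthesis, in which dibromomethyllithium adds to the ester and the resulting dibromoketone is deprotonated to 14, bromine–lithium exchange triggers the carbenoid 1,2-shift of the arylmethyl group to give 15, and the bulky silyl triflate silylates oxygen and not carbon.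

Step 14
Reactants: 17 3-phenylisoxazole
Product: 20 (triisopropylsiloxy)ethyne, via 5-lithio-3-phenylisoxazole 18 (not isolated), via lithium ethynolate 19 (not isolated)
Conditions: n-BuLi (1.0 equiv), THF, −78 to −20 °C; i-Pr3SiOTf, −78 °C to rt; distillation
Reagents that add atoms: triisopropylsilyl trifluoromethanesulfonate CC(C)[Si](OS(=O)(=O)C(F)(F)F)(C(C)C)C(C)C
Why: Lithiation at C5 gives 18, which on warming fragments into benzonitrile and ynolate 19 (the base-induced cleavage of 5-unsubstituted 3-arylisoxazoles), and the bulky silyl triflate should again silylate the ynolate on oxygen.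

Step 15
Reactants: 7 3-[3-acetyl-2,6-bis(benzyloxy)-4-methoxy-5-methylphenyl]propanoic acid; 16 triisopropyl[(3-ArC-prop-1-yn-1-yl)oxy]silane
Product: 23 racemic 4-(ArB-methyl)-2-(ArC-methyl)-3-(triisopropylsiloxy)cyclobut-2-en-1-one, via acid chloride 21 (not isolated), via ketene 22 (not isolated)
Conditions: (COCl)2, cat. DMF, CH2Cl2, 0 °C to rt, evaporate; then slow addition to 16 and Et3N in CH2Cl2, rt to 40 °C
Reagents that add atoms: none
Why: Dehydrochlorination of 21 gives aldoketene 22, which undergoes [2+2] cycloaddition with the siloxyalkyne, the nucleophilic alkyne carbon remote from oxygen bonding to the ketene carbonyl carbon so that the siloxy group ends on C3 between the two arms; slow addition keeps the ketene dilute and limits its dimerisation.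

Step 16
Reactants: 23 racemic 4-(ArB-methyl)-2-(ArC-methyl)-3-(triisopropylsiloxy)cyclobut-2-en-1-one; 20 (triisopropylsiloxy)ethyne
Product: 28 2-(ArB-methyl)-4-(ArC-methyl)-3,5-bis(triisopropylsiloxy)phenol, via vinylketene 24 (not isolated), via alkenylcyclobutenone 25 (not isolated), via dienylketene 26 (not isolated), via cyclohexadienone 27 (not isolated)
Conditions: 20 (3 equiv), toluene, 110 °C, sealed tube, argon
Reagents that add atoms: none
Why: Heating cleaves the C1–C4 bond of the cyclobutenone in a four-electron conrotatory electrocyclic opening, the arylmethyl group on C4 turning outward, to give vinylketene 24, whose ketene C=C bond adds alkyne 20 in a [2+2] cycloaddition to give 25, which opens again to dienylketene 26. Thermal disrotatory six-electron electrocyclisation of 26 joins the ketene carbon (ring A C2) to the former cyclobutenone C4 (ring A C3) and closes ring A as cyclohexadienone 27, which enolises to the phenol. This is the Danheiser benzannulation of a cyclobutenone with a siloxyalkyne, run here on a 3-siloxycyclobutenone so that the third oxygen of the phloroglucinol is already in place. No stereocentre remains in 28, since the sp3 carbons of 23, 25 and 27 are all lost on aromatisation. The step needs regioselectivity in the ketene–alkyne addition, and the oxygen lone pair of 20 secures it by making the CH terminus nucleophilic, so that this carbon bonds to the ketene carbonyl carbon (bond C1–C2) and the siloxy carbon to the ketene α-carbon (bond C5–C6), which leaves H on C1 between two oxygens. A silyl or proton shift that exchanged the two arms on the four-membered ring would be harmless, because both arrangements give the same triol after step 17.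

Step 17
Reactants: 28 2-(ArB-methyl)-4-(ArC-methyl)-3,5-bis(triisopropylsiloxy)phenol
Product: 29 2-{[3-acetyl-2,6-bis(benzyloxy)-4-methoxy-5-methylphenyl]methyl}-4-{[2,6-bis(benzyloxy)-4-methoxy-3-methyl-5-(2-methylpropanoyl)phenyl]methyl}benzene-1,3,5-triol
Conditions: Bu4NF (5 equiv), AcOH (5 equiv), THF, 0 °C to rt, argon
Reagents that add atoms: none
Why: Fluoride cleaves the two aryl silyl ethers and the silyl enol ether, whose enolate is protonated by the acetic acid buffer to restore the isobutyryl ketone, and the buffer keeps the air-sensitive phloroglucinol ring A from standing as its phenoxide.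

Step 18
Reactants: 29 2-{[3-acetyl-2,6-bis(benzyloxy)-4-methoxy-5-methylphenyl]methyl}-4-{[2,6-bis(benzyloxy)-4-methoxy-3-methyl-5-(2-methylpropanoyl)phenyl]methyl}benzene-1,3,5-triol
Product: 30 2-[(3-acetyl-2,6-dihydroxy-4-methoxy-5-methylphenyl)methyl]-4-{[2,6-dihydroxy-4-methoxy-3-methyl-5-(2-methylpropanoyl)phenyl]methyl}benzene-1,3,5-triol
Conditions: H2 (1 atm), 10% Pd/C, EtOAc–MeOH, rt
Reagents that add atoms: none
Why: Hydrogenolysis of the four aryl benzyl ethers over palladium, under which the hindered hydrogen-bonded aryl ketones and the diarylmethane bridges should not be reduced.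

Step 19
Reactants: 31 (R)-2-methylbutanoic acid
Product: 32 (R)-2-methylbutanoyl chloride
Conditions: (COCl)2, cat. DMF, CH2Cl2, 0 °C to rt
Reagents that add atoms: oxalyl chloride O=C(Cl)C(=O)Cl
Why: Acid chloride formation through the catalytic chloroiminium species at or below room temperature, conditions under which the α-stereocentre should stay untouched.

Step 20
Reactants: 30 2-[(3-acetyl-2,6-dihydroxy-4-methoxy-5-methylphenyl)methyl]-4-{[2,6-dihydroxy-4-methoxy-3-methyl-5-(2-methylpropanoyl)phenyl]methyl}benzene-1,3,5-triol; 32 (R)-2-methylbutanoyl chloride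
Product: 33 (2R)-1-{3-[(3-acetyl-2,6-dihydroxy-4-methoxy-5-methylphenyl)methyl]-5-{[2,6-dihydroxy-4-methoxy-3-methyl-5-(2-methylpropanoyl)phenyl]methyl}-2,4,6-trihydroxyphenyl}-2-methylbutan-1-one
Conditions: AlCl3 (excess), PhNO2–CH2Cl2, 0 °C to rt; cold 1 M HCl
Reagents that add atoms: none
Why: Friedel–Crafts acylation at C1 of ring A, the only unsubstituted aromatic carbon in the molecule and the most electron-rich one, with the configuration carried over unchanged from 32 as long as the temperature is kept low enough that the acylium ion does not equilibrate with the ketene.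

**Compound list**

1 | 2-methylbenzene-1,3,5-triol | Cc1c(O)cc(O)cc1O | starting material
2 | 1-(2,4,6-trihydroxy-3-methylphenyl)ethanone | CC(=O)c1c(O)cc(O)c(C)c1O | intermediate
3 | 1-[4,6-bis(benzyloxy)-2-hydroxy-3-methylphenyl]ethanone | CC(=O)c1c(OCc2ccccc2)cc(OCc2ccccc2)c(C)c1O | intermediate
4 | 1-[4,6-bis(benzyloxy)-2-methoxy-3-methylphenyl]ethanone | CC(=O)c1c(OCc2ccccc2)cc(OCc2ccccc2)c(C)c1OC | intermediate
5 | 1-[2,4-bis(benzyloxy)-3-bromo-6-methoxy-5-methylphenyl]ethanone | CC(=O)c1c(OCc2ccccc2)c(Br)c(OCc2ccccc2)c(C)c1OC | intermediate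
6 | ethyl 3-[3-acetyl-2,6-bis(benzyloxy)-4-methoxy-5-methylphenyl]propanoate | CCOC(=O)CCc1c(OCc2ccccc2)c(C)c(OC)c(C(C)=O)c1OCc1ccccc1 | intermediate
7 | 3-[3-acetyl-2,6-bis(benzyloxy)-4-methoxy-5-methylphenyl]propanoic acid | OC(=O)CCc1c(OCc2ccccc2)c(C)c(OC)c(C(C)=O)c1OCc1ccccc1 | intermediate
8 | 2-methyl-1-(2,4,6-trihydroxy-3-methylphenyl)propan-1-one | CC(C)C(=O)c1c(O)cc(O)c(C)c1O | intermediate
9 | 1-[4,6-bis(benzyloxy)-2-hydroxy-3-methylphenyl]-2-methylpropan-1-one | CC(C)C(=O)c1c(OCc2ccccc2)cc(OCc2ccccc2)c(C)c1O | intermediate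
10 | 1-[4,6-bis(benzyloxy)-2-methoxy-3-methylphenyl]-2-methylpropan-1-one | CC(C)C(=O)c1c(OCc2ccccc2)cc(OCc2ccccc2)c(C)c1OC | intermediate
11 | 1-[2,4-bis(benzyloxy)-3-bromo-6-methoxy-5-methylphenyl]-2-methylpropan-1-one | CC(C)C(=O)c1c(OCc2ccccc2)c(Br)c(OCc2ccccc2)c(C)c1OC | intermediate
12 | [1-(2,4-bis(benzyloxy)-3-bromo-6-methoxy-5-methylphenyl)-2-methylprop-1-enyl]oxy-triisopropylsilane (silyl enol ether of 11) | CC(C)=C(O[Si](C(C)C)(C(C)C)C(C)C)c1c(OCc2ccccc2)c(Br)c(OCc2ccccc2)c(C)c1OC | intermediate
13 | ethyl 2-{2,6-bis(benzyloxy)-4-methoxy-3-methyl-5-[2-methyl-1-(triisopropylsiloxy)prop-1-enyl]phenyl}acetate (ethyl 2-ArC-acetate) | CCOC(=O)Cc1c(OCc2ccccc2)c(C)c(OC)c(C(O[Si](C(C)C)(C(C)C)C(C)C)=C(C)C)c1OCc1ccccc1 | intermediate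
14 | lithium 3-ArC-1,1-dibromoprop-1-en-2-olate (formed in the flask, not isolated) | [Li]OC(Cc1c(OCc2ccccc2)c(C)c(OC)c(C(O[Si](C(C)C)(C(C)C)C(C)C)=C(C)C)c1OCc1ccccc1)=C(Br)Br | intermediate
15 | lithium 3-ArC-prop-1-yn-1-olate (formed in the flask, not isolated) | [Li]OC#CCc1c(OCc2ccccc2)c(C)c(OC)c(C(O[Si](C(C)C)(C(C)C)C(C)C)=C(C)C)c1OCc1ccccc1 | intermediate
16 | triisopropyl[(3-ArC-prop-1-yn-1-yl)oxy]silane (arm C siloxyalkyne) | CC(C)[Si](OC#CCc1c(OCc2ccccc2)c(C)c(OC)c(C(O[Si](C(C)C)(C(C)C)C(C)C)=C(C)C)c1OCc1ccccc1)(C(C)C)C(C)C | intermediate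
17 | 3-phenylisoxazole | c1ccc(-c2ccon2)cc1 | starting material
18 | 5-lithio-3-phenylisoxazole (formed in the flask, not isolated) | [Li]c1cc(-c2ccccc2)no1 | intermediate
19 | lithium ethynolate (formed in the flask, not isolated) | [Li]OC#C | intermediate
20 | (triisopropylsiloxy)ethyne | C#CO[Si](C(C)C)(C(C)C)C(C)C | intermediate
21 | 3-ArB-propanoyl chloride (formed in the flask, not isolated) | O=C(Cl)CCc1c(OCc2ccccc2)c(C)c(OC)c(C(C)=O)c1OCc1ccccc1 | intermediate
22 | 3-ArB-prop-1-en-1-one, the arm B ketene (formed in the flask, not isolated) | O=C=CCc1c(OCc2ccccc2)c(C)c(OC)c(C(C)=O)c1OCc1ccccc1 | intermediate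
23 | racemic 4-(ArB-methyl)-2-(ArC-methyl)-3-(triisopropylsiloxy)cyclobut-2-en-1-one | O=C1C(Cc2c(OCc3ccccc3)c(C)c(OC)c(C(C)=O)c2OCc2ccccc2)C(O[Si](C(C)C)(C(C)C)C(C)C)=C1Cc1c(OCc2ccccc2)c(C)c(OC)c(C(O[Si](C(C)C)(C(C)C)C(C)C)=C(C)C)c1OCc1ccccc1 | intermediate
24 | (Z)-5-ArB-2-(ArC-methyl)-3-(triisopropylsiloxy)penta-1,3-dien-1-one, the vinylketene (formed in the flask, not isolated) | O=C=C(Cc1c(OCc2ccccc2)c(C)c(OC)c(C(O[Si](C(C)C)(C(C)C)C(C)C)=C(C)C)c1OCc1ccccc1)/C(O[Si](C(C)C)(C(C)C)C(C)C)=C/Cc1c(OCc2ccccc2)c(C)c(OC)c(C(C)=O)c1OCc1ccccc1 | intermediate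
25 | racemic 4-(ArC-methyl)-4-[(Z)-3-ArB-1-(triisopropylsiloxy)prop-1-enyl]-3-(triisopropylsiloxy)cyclobut-2-en-1-one (formed in the flask, not isolated) | O=C1C=C(O[Si](C(C)C)(C(C)C)C(C)C)C1(Cc1c(OCc2ccccc2)c(C)c(OC)c(C(O[Si](C(C)C)(C(C)C)C(C)C)=C(C)C)c1OCc1ccccc1)/C(O[Si](C(C)C)(C(C)C)C(C)C)=C/Cc1c(OCc2ccccc2)c(C)c(OC)c(C(C)=O)c1OCc1ccccc1 | intermediate
26 | 7-ArB-4-(ArC-methyl)-3,5-bis(triisopropylsiloxy)hepta-1,3,5-trien-1-one, the dienylketene (formed in the flask, not isolated) | O=C=C/C(O[Si](C(C)C)(C(C)C)C(C)C)=C(Cc1c(OCc2ccccc2)c(C)c(OC)c(C(O[Si](C(C)C)(C(C)C)C(C)C)=C(C)C)c1OCc1ccccc1)\C(O[Si](C(C)C)(C(C)C)C(C)C)=C\Cc1c(OCc2ccccc2)c(C)c(OC)c(C(C)=O)c1OCc1ccccc1 | intermediate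
27 | racemic 6-(ArB-methyl)-4-(ArC-methyl)-3,5-bis(triisopropylsiloxy)cyclohexa-2,4-dien-1-one (formed in the flask, not isolated) | O=C1C=C(O[Si](C(C)C)(C(C)C)C(C)C)C(Cc2c(OCc3ccccc3)c(C)c(OC)c(C(O[Si](C(C)C)(C(C)C)C(C)C)=C(C)C)c2OCc2ccccc2)=C(O[Si](C(C)C)(C(C)C)C(C)C)C1Cc1c(OCc2ccccc2)c(C)c(OC)c(C(C)=O)c1OCc1ccccc1 | intermediate
28 | 2-(ArB-methyl)-4-(ArC-methyl)-3,5-bis(triisopropylsiloxy)phenol | Oc1cc(O[Si](C(C)C)(C(C)C)C(C)C)c(Cc2c(OCc3ccccc3)c(C)c(OC)c(C(O[Si](C(C)C)(C(C)C)C(C)C)=C(C)C)c2OCc2ccccc2)c(O[Si](C(C)C)(C(C)C)C(C)C)c1Cc1c(OCc2ccccc2)c(C)c(OC)c(C(C)=O)c1OCc1ccccc1 | intermediate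
29 | 2-{[3-acetyl-2,6-bis(benzyloxy)-4-methoxy-5-methylphenyl]methyl}-4-{[2,6-bis(benzyloxy)-4-methoxy-3-methyl-5-(2-methylpropanoyl)phenyl]methyl}benzene-1,3,5-triol | Oc1cc(O)c(Cc2c(OCc3ccccc3)c(C)c(OC)c(C(=O)C(C)C)c2OCc2ccccc2)c(O)c1Cc1c(OCc2ccccc2)c(C)c(OC)c(C(C)=O)c1OCc1ccccc1 | intermediate
30 | 2-[(3-acetyl-2,6-dihydroxy-4-methoxy-5-methylphenyl)methyl]-4-{[2,6-dihydroxy-4-methoxy-3-methyl-5-(2-methylpropanoyl)phenyl]methyl}benzene-1,3,5-triol | Oc1cc(O)c(Cc2c(O)c(C)c(OC)c(C(=O)C(C)C)c2O)c(O)c1Cc1c(O)c(C)c(OC)c(C(C)=O)c1O | intermediate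
31 | (R)-2-methylbutanoic acid | CC[C@@H](C)C(=O)O | starting material
32 | (R)-2-methylbutanoyl chloride | CC[C@@H](C)C(=O)Cl | intermediate
33 | (2R)-1-{3-[(3-acetyl-2,6-dihydroxy-4-methoxy-5-methylphenyl)methyl]-5-{[2,6-dihydroxy-4-methoxy-3-methyl-5-(2-methylpropanoyl)phenyl]methyl}-2,4,6-trihydroxyphenyl}-2-methylbutan-1-one | CC[C@@H](C)C(=O)c1c(O)c(Cc2c(O)c(C)c(OC)c(C(C)=O)c2O)c(O)c(Cc2c(O)c(C)c(OC)c(C(=O)C(C)C)c2O)c1O | target

**Step count**

Total: 20 steps. Longest linear sequence: 12 steps (steps 7 to 13, then 15, 16, 17, 18 and 20).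

**Steps most likely to fail**

1. Step 16. The 3-siloxy group stabilises the four-membered ring as a vinylogous ester, so ring opening may be too slow at temperatures the siloxyalkyne tolerates before its silyl group shifts from oxygen to carbon. The vinylketene may also be lost to dimerisation or to acylation of phenol already formed. The fallback builds the deacyl trimer by Mannich chemistry and sets out from 4 and 10. Hydrogenolysis of 4 (H2, Pd/C) should give 1-(4,6-dihydroxy-2-methoxy-3-methylphenyl)ethanone F1, and the same treatment of 10 should give 1-(4,6-dihydroxy-2-methoxy-3-methylphenyl)-2-methylpropan-1-one F2. Aminomethylation of each at its only free ring carbon (aqueous formaldehyde, dimethylamine, EtOH) should give 1-{3-[(dimethylamino)methyl]-2,4-dihydroxy-6-methoxy-5-methylphenyl}ethanone F3 and 1-{3-[(dimethylamino)methyl]-2,4-dihydroxy-6-methoxy-5-methylphenyl}-2-methylpropan-1-one F4. Heating F3 with an excess of commercial benzene-1,3,5-triol in dioxane should expel dimethylamine and alkylate the triol once, giving 2-[(3-acetyl-2,6-dihydroxy-4-methoxy-5-methylphenyl)methyl]benzene-1,3,5-triol F5. Heating F5 with F4 in the same way should attach the second arm and rejoin the route at 30.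

2. Step 13. The lithium amide or dibromomethyllithium may deprotonate the arylacetate CH2 instead of adding to the ester, and n-BuLi may attack the benzylic ether positions while the mixture warms. The fallback oxidises a terminal alkyne instead and sets out from 13. Reduction with i-Bu2AlH (CH2Cl2, −78 °C) should give 2-ArC-acetaldehyde F6. Ohira–Bestmann homologation (dimethyl (1-diazo-2-oxopropyl)phosphonate, K2CO3, MeOH) should give 3-ArC-prop-1-yne F7. Deprotonation with LiN(SiMe3)2, oxidation of the acetylide with lithium tert-butyl peroxide (THF, −78 to 0 °C) to ynolate 15 and silylation with i-Pr3SiOTf should rejoin the route at 16.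

3. Step 20. The α-stereocentre may lose configurational purity through acylium–ketene equilibration or enolisation of the AlCl3-complexed aryl ketone, and the strong Lewis acid may cleave or shift the arylmethyl bridges on ring A. The fallback is a Houben–Hoesch acylation and sets out from 32 and 30. Aqueous ammonia should convert 32 into (R)-2-methylbutanamide F8, and dehydration with (CF3CO)2O and pyridine at 0 °C should give (R)-2-methylbutanenitrile F9. Treating 30 with F9, ZnCl2 and HCl gas in Et2O at 0 °C should give the C1 ketiminium chloride F10 through a nitrilium ion that cannot form a ketene. Mild aqueous hydrolysis of F10 should rejoin the route at 33.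

**Further compounds**

F1 | step 16 | 1-(4,6-dihydroxy-2-methoxy-3-methylphenyl)ethanone | CC(=O)c1c(O)cc(O)c(C)c1OC
F2 | step 16 | 1-(4,6-dihydroxy-2-methoxy-3-methylphenyl)-2-methylpropan-1-one | CC(C)C(=O)c1c(O)cc(O)c(C)c1OC
F3 | step 16 | 1-{3-[(dimethylamino)methyl]-2,4-dihydroxy-6-methoxy-5-methylphenyl}ethanone | CC(=O)c1c(O)c(CN(C)C)c(O)c(C)c1OC
F4 | step 16 | 1-{3-[(dimethylamino)methyl]-2,4-dihydroxy-6-methoxy-5-methylphenyl}-2-methylpropan-1-one | CC(C)C(=O)c1c(O)c(CN(C)C)c(O)c(C)c1OC
F5 | step 16 | 2-[(3-acetyl-2,6-dihydroxy-4-methoxy-5-methylphenyl)methyl]benzene-1,3,5-triol | CC(=O)c1c(O)c(Cc2c(O)cc(O)cc2O)c(O)c(C)c1OC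
F6 | step 13 | 2-ArC-acetaldehyde | O=CCc1c(OCc2ccccc2)c(C)c(OC)c(C(O[Si](C(C)C)(C(C)C)C(C)C)=C(C)C)c1OCc1ccccc1
F7 | step 13 | 3-ArC-prop-1-yne | C#CCc1c(OCc2ccccc2)c(C)c(OC)c(C(O[Si](C(C)C)(C(C)C)C(C)C)=C(C)C)c1OCc1ccccc1
F8 | step 20 | (R)-2-methylbutanamide | CC[C@@H](C)C(N)=O
F9 | step 20 | (R)-2-methylbutanenitrile | CC[C@@H](C)C#N
F10 | step 20 | (R)-configured C1 ketiminium chloride of 33 | CC[C@@H](C)C(=[NH2+])c1c(O)c(Cc2c(O)c(C)c(OC)c(C(C)=O)c2O)c(O)c(Cc2c(O)c(C)c(OC)c(C(=O)C(C)C)c2O)c1O.[Cl-]
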